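The numbers were chosen freely; what happens was integrated by code.

A small charge of Q, 0.20 M, met Z at different strengths, and I wanted the G standing after 20 min.

| setting | birch | alder | larch |
|---|---|---|---|
| Q | 0.20 M | 0.20 M | 0.20 M |
| Z | 0.250 M | 0.800 M | 2.50 M |
| time | 20 min | 20 min | 20 min |

    G + Z → G.Z (k1 = 0.12 M⁻¹ min⁻¹)
    L + Z → J + D (k2 = 0.40 M⁻¹ min⁻¹)
    E + Z → J + G (k3 = 0.19 M⁻¹ min⁻¹)
    D + Z → J + E (k4 = 0.22 M⁻¹ min⁻¹)
    Q + Z → J + L (k5 = 0.32 M⁻¹ min⁻¹)

* amount of G at the end, in percent of the Q charged for birch, alder, larch, in this order
* the shape of the row from first to last (rises all the way / falls, then rises / hardly changes / falls all the way / rises, then falls)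

- "hardly changes" means that all values lie within two and a half points (for a concentration: within two and a half percent of the largest)
- run time (birch): 20 min

The concentration that set the order of the rate was that of Z: each step took Z as its partner, so at a given [Z] each was pseudo-first-order with rate constant k[Z]. I therefore measured progress by the dose θ, the time integral of [Z]: in θ the chain from Q through L, D and E to G and G.Z runs the same way whatever path [Z] takes. I called the mean θ a Q needs to become G, the sum of the inverse rate constants along that way, the arrival dose S = 926 M·s.

The ladder, as half-lives at birch's charge of Z, each by its own step alone, ran L 6.9 min, Q 8.7 min, D 13 min, E 15 min, G 23 min, and a change of Z moves these rungs by one common factor. L lived shorter than the Q feeding it, so I expected it to follow Q. D and E lived longer than Q, so I expected them to collect. G lived longest, and adding its inverse rate constant to S gave the mean dose at which a Q leaves G, θ = 1430 M·s.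

Since Z can only fall, charge times time is a ceiling on θ: 300 M·s for birch, below S, and 960 M·s for alder, about S. In larch each Q takes at most 5 Z, so [Z] does not fall below 1.50 M and θ reaches at least 1800 M·s, past that mean dose. I committed to a row that rises, then falls, and to no figures.

The forecast put the row at 0.6 %, 17 % and 10.5 %, rises, then falls, holding that alder “leaves G near its peak”. Its figures go beyond my reckoning, and on the shape we agree.

The row came to 0.669 %, 17.7 % and 12.1 %: it rises, then falls, with the turn at 1.4 M of Z. Alder ended with 4.97 % of its Q left. Q has a single exit, so the logarithm of its inverse share, divided by that step's rate constant, reads θ: 0.608 S for alder at the end. Read the same way, larch at 10.0 min stood at 1.28 S with G at 32.8 %, and alder at 200 min stood at 1.21 S with G at 33.3 %.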